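**Retrosynthetic overview**
1. Feature: the dihydropyran enol ether O–Cα(ring B)=Cβ(ring A), tied through Cβ to the cyclobutane CH (C1) and through oxygen to the C(CH3)–O carbon (C3). It is read as an aryl alkyne C1–Cβ≡Cα–ring B across which the cis C3 oxygen and ring A have added from opposite sides.
2. Last ring: the oxepine, opened at the diaryl ether bond O–C(ring A). It closes by Ullmann reaction of the ring B ortho-phenol with a ring A bromide.
3. Key disconnection: O–Cα and Cβ–C(ring A) together, back to a bicyclic aryl alkynol and a 2-bromo-1-iodo ring A fragment. This closes the pyran.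
4. The alkynol comes from Sonogashira coupling of an ethynyl carbinol with silylated 4-iodoresorcinol. The ethynyl carbinol comes from a tricyclic γ-lactone through its lactol and a one-carbon alkynylation.
5. The lactone comes from an intramolecular [2+2] photocycloaddition of an (R)-butenolide, with C3 set by Sharpless epoxidation of geraniol. Ring order: butenolide (temporary), cyclopentane and cyclobutane together, pyran, oxepine.

Key step: step 12

Locants used throughout:
- C1 is the cyclobutane CH that carries the carbonyl or alkyne carbon.
- C2 and C6 are the ring-fusion CH groups.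
- C3 is the C(CH3)–O carbon, C4 and C5 are the CH2 groups, and C7 is the C(CH3)2 carbon.
- Cβ is bound to C1 and Cα to ring B. Ring A carries the prenyl group.

Remark: all three phenols are carried as triisopropylsilyl ethers. If needed, the enantiomeric purity reached in step 1 could be raised by recrystallisation at the tricyclic lactone stage.

**Step 1**
Reactants: 1 geraniol
Product: 2 (2R,3R)-2,3-epoxygeraniol
Conditions: Ti(OiPr)4 (5 mol %), D-(−)-diethyl tartrate (6 mol %), t-BuOOH, 4 Å MS, CH2Cl2, −20 °C
Reagents that add atoms: tert-butyl hydroperoxide CC(C)(C)OO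
Why: Sharpless asymmetric epoxidation is directed by the allylic hydroxyl to the 2,3-alkene only, and the D-(−)-tartrate/titanium complex delivers oxygen to the face that gives the (2R,3R)-epoxide, which fixes C3, the centre from which all others are later derived.

**Step 2**
Reactants: 2 (2R,3R)-2,3-epoxygeraniol
Product: 3 (2S,3R)-1-chloro-2,3-epoxy-3,7-dimethyloct-6-ene
Conditions: PPh3, CCl4, NaHCO3, reflux
Reagents that add atoms: carbon tetrachloride ClC(Cl)(Cl)Cl
Why: Appel chlorination replaces the primary hydroxyl by SN2 under nearly neutral conditions, leaving the epoxide and both stereocentres untouched (the C2 descriptor changes through priorities only).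

**Step 3**
Reactants: 3 (2S,3R)-1-chloro-2,3-epoxy-3,7-dimethyloct-6-ene
Product: 5 (4R)-4-hydroxy-4,8-dimethylnon-7-en-2-ynoic acid, via dilithiated (R)-dehydrolinalool 4 (not isolated)
Conditions: n-BuLi (3.3 equiv), THF, −78 to −20 °C; CO2, −78 °C to rt; aq. HCl to pH 3
Reagents that add atoms: carbon dioxide O=C=O
Why: Base-induced double elimination of a 2,3-epoxy chloride (deprotonation next to chlorine with opening of the C2–O bond, then dehydrochlorination of the chlorovinyl alkoxide) gives the lithium acetylide alkoxide without ever breaking the C3–O bond, so C3 stays (R), and carboxylation of the acetylide adds the future Cβ.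

**Step 4**
Reactants: 5 (4R)-4-hydroxy-4,8-dimethylnon-7-en-2-ynoic acid
Product: 7 (5R)-5-methyl-5-(4-methylpent-3-en-1-yl)furan-2(5H)-one, via (2Z)-hydroxy dienoic acid 6 (not isolated)
Conditions: H2 (1 atm), Pd/CaCO3 poisoned with Pb(OAc)2 (Lindlar catalyst), quinoline, EtOAc, rt; then PPTS (cat.), toluene, 50 °C
Reagents that add atoms: none
Why: Lindlar semi-hydrogenation adds hydrogen syn to the ynoic acid much faster than to the trisubstituted alkene, and the (Z)-γ-hydroxy acid so formed lactonises to the butenolide with C3 unchanged.

**Step 5**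
Reactants: 7 (5R)-5-methyl-5-(4-methylpent-3-en-1-yl)furan-2(5H)-one
Product: 8 all-cis tricyclic γ-lactone (1R,2R,3R,6S): cyclobutane C1–C2–C6–C7 fused to the cyclopentane C2–C3–C4–C5–C6 and to the lactone O–C3–C2–C1–C(=O)
Conditions: hν (300 nm), MeCN/acetone 9:1, 0.01 M, degassed, rt
Reagents that add atoms: none
Why: In this triplet-sensitised intramolecular enone–alkene [2+2] photocycloaddition of a γ-tethered butenolide the three-atom tether enforces first closure of the five-membered ring (C2–C6) and hence the straight adduct (C1–C7), and because the chain hangs from C3 it reaches only one face of the butenolide, so C1, C2 and C6 are set all-cis relative to C3 (H-1, H-2, H-6 and the C3 methyl on one face).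

**Step 6**
Reactants: 8 all-cis tricyclic γ-lactone
Product: 9 tricyclic lactol (anomeric mixture at the new CH(OH) carbon)
Conditions: i-Bu2AlH (1.1 equiv), CH2Cl2, −78 °C; aq. potassium sodium tartrate
Reagents that add atoms: none
Why: Partial reduction of a lactone with diisobutylaluminium hydride stops at the aluminium lactolate at −78 °C, no ring stereocentre is involved, and the configuration of the lactol carbon is of no consequence.

**Step 7**
Reactants: 9 tricyclic lactol
Product: 11 ethynyl carbinol (C1-ethynyl cis to C3-OH on the all-cis bicyclo[3.2.0]heptane; 1S,2R,3R,6S where the C1 descriptor changes through priorities only), via ring-opened hydroxy aldehyde 10 (not isolated)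
Conditions: dimethyl (1-diazo-2-oxopropyl)phosphonate, K2CO3, MeOH, 0 °C to rt
Reagents that add atoms: dimethyl (1-diazo-2-oxopropyl)phosphonate CC(=O)C(=[N+]=[N-])P(=O)(OC)OC
Why: The Ohira–Bestmann variant of the Seyferth–Gilbert homologation intercepts the aldehyde tautomer 10 of the lactol and turns CHO into Cβ≡Cα–H under mild carbonate conditions chosen to preserve the α-stereocentre C1, so the alkyne stays cis to the C3 hydroxyl.

**Step 8**
Reactants: 12 4-iodoresorcinol
Product: 13 1-iodo-2,4-bis(triisopropylsilyloxy)benzene
Conditions: TIPSCl (2.4 equiv), imidazole, DMF, rt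
Reagents that add atoms: triisopropylsilyl chloride CC(C)[Si](Cl)(C(C)C)C(C)C
Why: Imidazole-promoted silylation of both phenols is routine, and the bulky triisopropylsilyl group is taken because its aryl ethers withstand amine bases and hindered alkoxides yet fall to fluoride at the end.

**Step 9**
Reactants: 11 ethynyl carbinol; 13 1-iodo-2,4-bis(triisopropylsilyloxy)benzene
Product: 14 bicyclic aryl alkynol: C1–Cβ≡Cα–[2,4-bis(triisopropylsilyloxy)phenyl] cis to the free C3 hydroxyl (1R,2R,3R,6S)
Conditions: PdCl2(PPh3)2 (3 mol %), CuI (6 mol %), Et3N, THF, 45 °C, degassed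
Reagents that add atoms: none
Why: Sonogashira coupling of a terminal alkyne with an aryl iodide runs under amine base, which the free tertiary alcohol and the aryl silyl ethers tolerate, and it touches no stereocentre.

**Step 10**
Reactants: 15 3-bromo-4-iodophenol; 16 prenyl bromide
Product: 17 5-bromo-4-iodo-2-(3-methylbut-2-en-1-yl)phenol
Conditions: NaH, toluene, 0 °C; then 16, rt to 50 °C
Reagents that add atoms: none
Why: In the ortho-C-alkylation of a sodium phenoxide with an allylic bromide in a non-polar solvent the tight ion pair shields oxygen and guides SN2 attack to the ortho carbon, and of the two ortho positions the one para to bromine is open whereas the other is blocked by the neighbouring bromine.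

**Step 11**
Reactants: 17 5-bromo-4-iodo-2-(3-methylbut-2-en-1-yl)phenol
Product: 18 ring A iodide, 1-bromo-2-iodo-4-(3-methylbut-2-en-1-yl)-5-(triisopropylsilyloxy)benzene
Conditions: TIPSCl, imidazole, DMF, 40 °C
Reagents that add atoms: triisopropylsilyl chloride CC(C)[Si](Cl)(C(C)C)C(C)C
Why: Routine imidazole-promoted O-silylation masks the phenol so that no phenoxide interferes with the palladium step, and it leaves the C–I, C–Br and prenyl groups untouched.

**Step 12**
Reactants: 14 bicyclic aryl alkynol; 18 ring A iodide
Product: 20 tricyclic 2,3-diaryl pyran enol ether (ring B on Cα; ring A with its bromide on Cβ; three triisopropylsilyl ethers; 1R,2R,3R,6S), via lithium alkoxide 19 (not isolated)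
Conditions: LiN(SiMe3)2 (1.05 equiv), THF, 0 °C; then 18 (1.2 equiv), Pd(PPh3)4 (10 mol %), THF, 65 °C
Reagents that add atoms: none
Why: Zerovalent palladium inserts into the C–I bond of 18; the arylpalladium iodide formed (divalent palladium) binds the triple bond of 19 from its open outer side, the C3 alkoxide adds to Cα from the inner side, and the vinyl(aryl)palladium centred on Cβ collapses by reductive elimination, so O–Cα and Cβ–C(ring A) arise in one catalytic turn. The closest known reaction type is the palladium-catalysed arylative cyclisation of alkynol alkoxides and of ortho-alkynylphenols with aryl halides (anti-oxypalladation followed by reductive elimination), which with simple pent-4-yn-1-ols usually closes 5-exo. Here the pyran must close 6-endo-dig, an anti addition by necessity, since oxygen and C1 end up cis on the ring double bond and rings A and B therefore also cis, as the oxepine needs; no stereocentre is formed and C1, C2, C3 and C6 are not touched. Three substrate features should secure 6-endo over 5-exo attack: in the all-cis cage the C3 oxygen hangs over the alkyne about equally far from both carbons, the 2,4-bis(silyloxy)phenyl donor makes Cα the carbon that carries positive charge in the π-complex, and 5-exo closure would have to raise a diarylmethylidene group against the C7 methyl groups. Insertion at C–I before C–Br follows from the reactivity gap of the two bonds towards Pd(PPh3)4 at 65 °C, and the hindered alkyne together with a bulky tertiary alkoxide, which binds poorly to the crowded metal and cannot undergo β-hydride elimination, disfavours syn carbopalladation and inner-sphere Pd–O insertion. The triisopropylsilyl ethers resist transfer to the alkoxide, which keeps the ring B ortho-oxygen masked and shuts off 5-endo benzofuran closure.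

**Step 13**
Reactants: 20 tricyclic 2,3-diaryl pyran enol ether
Product: 21 triphenol bromide (same skeleton, three free phenols, ring A bromide retained)
Conditions: n-Bu4NF (3.3 equiv), AcOH (3.3 equiv), THF, 0 °C, Ar
Reagents that add atoms: none
Why: Fluoride cleaves the three aryl O–Si bonds through the strong Si–F bond, and the acetic acid buffer keeps the medium nearly neutral so that the enol ether, the prenyl group and the aryl bromide persist.

**Step 14**
Reactants: 21 triphenol bromide
Product: 22 target CNP0185814.1
Conditions: CuI (20 mol %), N,N-dimethylglycine (40 mol %), Cs2CO3 (4 equiv), 1,4-dioxane (0.005 M), 100 °C, Ar; aq. NH4Cl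
Reagents that add atoms: none
Why: In this intramolecular Ullmann diaryl ether synthesis catalysed by monovalent copper only the ring B ortho-oxygen among the three phenoxides can reach the C–Br carbon, towards which the Z enol ether double bond holds it, so the seven-membered oxepine closes while high dilution holds back intermolecular arylation, and no stereocentre is affected.

**Compound list**
1 | geraniol, (2E)-3,7-dimethylocta-2,6-dien-1-ol | CC(C)=CCC/C(C)=C/CO | starting material
2 | (2R,3R)-2,3-epoxygeraniol | OC[C@H]1O[C@]1(C)CCC=C(C)C | intermediate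
3 | (2S,3R)-1-chloro-2,3-epoxy-3,7-dimethyloct-6-ene | ClC[C@H]1O[C@]1(C)CCC=C(C)C | intermediate
4 | dilithiated (R)-dehydrolinalool (lithium acetylide alkoxide, not isolated) | [Li]C#C[C@](C)(O[Li])CCC=C(C)C | intermediate
5 | (4R)-4-hydroxy-4,8-dimethylnon-7-en-2-ynoic acid | OC(=O)C#C[C@](C)(O)CCC=C(C)C | intermediate
6 | (2Z,4R)-4-hydroxy-4,8-dimethylnona-2,7-dienoic acid (not isolated) | OC(=O)/C=C\[C@](C)(O)CCC=C(C)C | intermediate
7 | (5R)-5-methyl-5-(4-methylpent-3-en-1-yl)furan-2(5H)-one | O=C1C=C[C@@](C)(CCC=C(C)C)O1 | intermediate
8 | all-cis tricyclic γ-lactone (1R,2R,3R,6S) | O=C1[C@@H]2[C@H]3[C@H](CC[C@@]3(C)O1)C2(C)C | intermediate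
9 | tricyclic lactol (anomeric mixture) | OC1[C@@H]2[C@H]3[C@H](CC[C@@]3(C)O1)C2(C)C | intermediate
10 | ring-opened hydroxy aldehyde, C1-CHO cis to C3-OH (not isolated) | O=C[C@@H]1[C@H]2[C@H](CC[C@@]2(C)O)C1(C)C | intermediate
11 | ethynyl carbinol, C1-ethynyl cis to C3-OH on the all-cis 3,7,7-trimethylbicyclo[3.2.0]heptane core | C#C[C@@H]1[C@H]2[C@H](CC[C@@]2(C)O)C1(C)C | intermediate
12 | 4-iodoresorcinol | Oc1ccc(I)c(O)c1 | starting material
13 | 1-iodo-2,4-bis(triisopropylsilyloxy)benzene | CC(C)[Si](C(C)C)(C(C)C)Oc1ccc(I)c(O[Si](C(C)C)(C(C)C)C(C)C)c1 | intermediate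
14 | bicyclic aryl alkynol (key-step precursor) | CC(C)[Si](C(C)C)(C(C)C)Oc1ccc(C#C[C@@H]2[C@H]3[C@H](CC[C@@]3(C)O)C2(C)C)c(O[Si](C(C)C)(C(C)C)C(C)C)c1 | intermediate
15 | 3-bromo-4-iodophenol | Oc1ccc(I)c(Br)c1 | starting material
16 | prenyl bromide, 1-bromo-3-methylbut-2-ene | CC(C)=CCBr | starting material
17 | 5-bromo-4-iodo-2-(3-methylbut-2-en-1-yl)phenol | CC(C)=CCc1cc(I)c(Br)cc1O | intermediate
18 | ring A iodide, 1-bromo-2-iodo-4-(3-methylbut-2-en-1-yl)-5-(triisopropylsilyloxy)benzene (key-step precursor) | CC(C)=CCc1cc(I)c(Br)cc1O[Si](C(C)C)(C(C)C)C(C)C | intermediate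
19 | lithium alkoxide of 14 (not isolated) | CC(C)[Si](C(C)C)(C(C)C)Oc1ccc(C#C[C@@H]2[C@H]3[C@H](CC[C@@]3(C)O[Li])C2(C)C)c(O[Si](C(C)C)(C(C)C)C(C)C)c1 | intermediate
20 | tricyclic 2,3-diaryl pyran enol ether (key-step product) | CC(C)[Si](C(C)C)(C(C)C)Oc1ccc(c(O[Si](C(C)C)(C(C)C)C(C)C)c1)C1=C(c2cc(CC=C(C)C)c(O[Si](C(C)C)(C(C)C)C(C)C)cc2Br)[C@@H]2[C@H]3[C@H](CC[C@@]3(C)O1)C2(C)C | intermediate
21 | triphenol bromide | Oc1ccc(c(O)c1)C1=C(c2cc(CC=C(C)C)c(O)cc2Br)[C@@H]2[C@H]3[C@H](CC[C@@]3(C)O1)C2(C)C | intermediate
22 | CNP0185814.1 | CC(C)=CCc1cc2c(cc1O)Oc1cc(O)ccc1C1=C2[C@@H]2[C@H]3[C@H](CC[C@@]3(C)O1)C2(C)C | target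

**Step count**
Total: 14 steps. Longest linear sequence: 11 steps (1–7, 9, 12, 13, 14).

**Steps most likely to fail**

Step 12.
- What may go wrong: alkoxide attack at Cβ (5-exo closure), syn carbopalladation of the alkyne outrunning oxypalladation, or silyl transfer that unmasks the ring B ortho-oxygen.
- The fallback sets out from 14 and 18 and returns at 20. It makes the two bonds one after the other.
- Iodocyclisation of 14 (I2, NaHCO3, MeCN, 0 °C) should close the pyran 6-endo to the β-iodo enol ether F1, because the strongly polarising iodonium electrophile responds more sharply to the donor aryl group.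
- Iodine–magnesium exchange on 18 (i-PrMgCl·LiCl, THF, −40 °C) and quenching with 2-isopropoxy-4,4,5,5-tetramethyl-1,3,2-dioxaborolane gives the ring A pinacol boronate F2.
- Suzuki–Miyaura coupling of the two (PdCl2(dppf), K3PO4, dioxane/H2O, 60 °C, vinyl C–I before aryl C–Br) gives 20.

Step 14.
- What may go wrong: sluggish activation of the electron-rich, phenoxide-bearing C–Br bond, intermolecular O-arylation by the two other phenoxides, and oxidative degradation of the triphenolate at 100 °C.
- The fallback sets out from 20 and returns at 22. It inverts the polarity of ring A.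
- Bromine–lithium exchange (n-BuLi, THF, −78 °C), B(OiPr)3 and aq. NH4Cl give the tris-silylated ring A boronic acid F3.
- Buffered desilylation (n-Bu4NF, AcOH, THF, 0 °C) gives the trihydroxy boronic acid F4.
- Intramolecular Chan–Lam coupling (Cu(OAc)2, pyridine, 4 Å MS, air, CH2Cl2, rt, high dilution) closes the oxepine at room temperature to 22.

Step 7.
- What may go wrong: slow ring opening of the lactol, and base-mediated epimerisation at C1 of the open aldehyde before homologation. The alkyne would then sit trans to the C3 hydroxyl and could not cyclise.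
- The fallback sets out from 9 and returns at 11. It avoids carbonate and methanol altogether.
- Corey–Fuchs olefination with the preformed, essentially non-basic ylide (CBr4, PPh3, Zn, CH2Cl2, 0 °C to rt) gives the dibromoalkene carbinol F5.
- n-BuLi (3.2 equiv, THF, −78 °C to rt, then H2O) converts it to 11 by elimination and bromine–lithium exchange. C1 then carries no acidifying carbonyl group.

**Further compounds**
F1 | step 12 | β-iodo enol ether (6-endo iodocyclisation product of 14) | CC(C)[Si](C(C)C)(C(C)C)Oc1ccc(c(O[Si](C(C)C)(C(C)C)C(C)C)c1)C1=C(I)[C@@H]2[C@H]3[C@H](CC[C@@]3(C)O1)C2(C)C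
F2 | step 12 | ring A pinacol boronate | CC(C)=CCc1cc(B2OC(C)(C)C(C)(C)O2)c(Br)cc1O[Si](C(C)C)(C(C)C)C(C)C
F3 | step 14 | tris-silylated ring A boronic acid | CC(C)[Si](C(C)C)(C(C)C)Oc1ccc(c(O[Si](C(C)C)(C(C)C)C(C)C)c1)C1=C(c2cc(CC=C(C)C)c(O[Si](C(C)C)(C(C)C)C(C)C)cc2B(O)O)[C@@H]2[C@H]3[C@H](CC[C@@]3(C)O1)C2(C)C
F4 | step 14 | trihydroxy boronic acid | Oc1ccc(c(O)c1)C1=C(c2cc(CC=C(C)C)c(O)cc2B(O)O)[C@@H]2[C@H]3[C@H](CC[C@@]3(C)O1)C2(C)C
F5 | step 7 | dibromoalkene carbinol | BrC(Br)=C[C@@H]1[C@H]2[C@H](CC[C@@]2(C)O)C1(C)C
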